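**Retrosynthetic overview**
- The bond between the bridging CH2 and chromone C6 is disconnected together with the C7–C8 bond of the chromone benzene ring. This gives the isochromanone benzylic ammonium salt 10 (a para-quinone methide precursor) and the 4-pyranone β-keto ester 14.
- Enabling feature: chromone C6 lies between the oxygen-bearing C5 and C7, so in the unfolded chain it is the α-carbon of a β-keto ester, and O1/C2/C3/C4/C4a/C8a are a 2,6-dimethyl-4-pyranone whose 2-methyl carbon (future C8) is vinylogously acidic. In the other half the 8-OH of the isochromanone is para to C5, so a C5–CH2–NMe3+ group collapses to a quinone methide.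
- Key step: the enolate of 14 adds to the quinone methide and, in the same flask, the pyranone 2-methyl anion closes onto the ester (Claisen). The chromone benzene ring is built around the new bond, which puts the bridge at C6 and not C8 by construction.
- Ring order: the isochromanone lactone ring (step 2, C3 from (R)-propylene oxide) and the pyranone ring (step 7) come first, the chromone benzene ring last (step 9); 7-O-methylation and debenzylation follow.

Key step: step 9

Remark: 2,4-dimethoxy-3-methylbenzoic acid, (R)-propylene oxide and dehydroacetic acid are taken as commercial; the transient α-carbon of adduct 16 is formed as both epimers and is drawn without configuration because it becomes aromatic C6.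

Step 1
Reactants: 1 2,4-dimethoxy-3-methylbenzoic acid
Product: 3 N,N-diethyl-2,4-dimethoxy-3-methylbenzamide, via acid chloride 2 (not isolated)
Conditions: (COCl)2, cat. DMF, CH2Cl2, 0 °C → rt; then Et2NH (3 equiv), CH2Cl2, 0 °C → rt
Reagents that add atoms: diethylamine CCNCC
Why: Acyl chloride formation followed by amidation (Schotten–Baumann type) should give the tertiary amide that serves as the directing group for the next step.

Step 2
Reactants: 3 N,N-diethyl-2,4-dimethoxy-3-methylbenzamide, 4 (R)-propylene oxide
Product: 6 (3R)-6,8-dimethoxy-3,7-dimethylisochroman-1-one, via hydroxy amide 5 (not isolated)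
Conditions: s-BuLi, TMEDA, THF, −78 °C; 4, CuI (10 mol %), −78 → 0 °C; aq NH4Cl; then p-TsOH·H2O, PhMe, reflux
Reagents that add atoms: none
Why: Directed ortho-metalation should occur at the only position ortho to the CONEt2 group, the copper-assisted SN2 opening of the epoxide at its CH2 terminus leaves the stereocentre of 4 untouched so that C3 is (R), and acid-promoted lactonisation expels diethylamine.

Step 3
Reactants: 6 (3R)-6,8-dimethoxy-3,7-dimethylisochroman-1-one
Product: 7 (3R)-6,8-dihydroxy-3,7-dimethylisochroman-1-one
Conditions: BBr3 (3 equiv), CH2Cl2, −78 → 0 °C; H2O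
Reagents that add atoms: none
Why: Lewis-acid ether cleavage with BBr3 should remove both aryl methyl ethers, while the secondary, non-benzylic lactone C–O bond does not ionise at low temperature, so C3 keeps its configuration.

Step 4
Reactants: 7 (3R)-6,8-dihydroxy-3,7-dimethylisochroman-1-one
Product: 8 (3R)-6-(benzyloxy)-8-hydroxy-3,7-dimethylisochroman-1-one
Conditions: BnBr (1.05 equiv), K2CO3, acetone, 50 °C
Reagents that add atoms: benzyl bromide BrCc1ccccc1
Why: Williamson etherification should be selective for the 6-OH because the 8-OH is locked in a hydrogen bond to the lactone carbonyl and is far less nucleophilic.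

Step 5
Reactants: 8 (3R)-6-(benzyloxy)-8-hydroxy-3,7-dimethylisochroman-1-one
Product: 9 (3R)-6-(benzyloxy)-5-[(dimethylamino)methyl]-8-hydroxy-3,7-dimethylisochroman-1-one
Conditions: CH2=NMe2+ I− (1.5 equiv), K2CO3, MeCN, 50 °C
Reagents that add atoms: dimethylmethyleneiminium iodide C=[N+](C)C.[I-]
Why: Mannich aminomethylation of the phenolate can only take place at C5, the single unsubstituted ring position, which is para to the 8-OH and ortho to the 6-benzyloxy group.

Step 6
Reactants: 9 (3R)-6-(benzyloxy)-5-[(dimethylamino)methyl]-8-hydroxy-3,7-dimethylisochroman-1-one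
Product: 10 [(3R)-6-(benzyloxy)-8-hydroxy-3,7-dimethyl-1-oxoisochroman-5-yl]methyl(trimethyl)ammonium iodide
Conditions: MeI (3 equiv), acetone, rt; filter
Reagents that add atoms: iodomethane CI
Why: Menshutkin quaternisation of the tertiary amine (no base present, so the chelated phenol is not methylated) installs the trimethylammonium leaving group needed for quinone methide formation.

Step 7
Reactants: 11 dehydroacetic acid (3-acetyl-4-hydroxy-6-methyl-2H-pyran-2-one)
Product: 12 2,6-dimethyl-4-oxo-4H-pyran-3-carboxylic acid
Conditions: aq H2SO4 (ca. 85%), 130 °C, short contact time; ice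
Reagents that add atoms: none
Why: In hot sulfuric acid the 2-pyranone lactone should open to 2-acetyl-3,5-dioxohexanoic acid, which recloses through the acetyl oxygen by cyclodehydration to the 4-pyranone-3-carboxylic acid (the classical acid isomerisation of dehydroacetic acid).

Step 8
Reactants: 12 2,6-dimethyl-4-oxo-4H-pyran-3-carboxylic acid
Product: 14 methyl 3-(2,6-dimethyl-4-oxo-4H-pyran-3-yl)-3-oxopropanoate, via acyl imidazolide 13 (not isolated)
Conditions: CDI, THF, rt; then KO2CCH2CO2Me, MgCl2, Et3N, THF–MeCN, rt → 50 °C; aq HCl
Reagents that add atoms: potassium methyl malonate COC(=O)CC(=O)[O-].[K+]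
Why: C-Acylation of the magnesium enolate of the malonate half-ester by the acyl imidazolide and decarboxylation on acidic work-up (Masamune-type β-keto ester synthesis) proceed under near-neutral conditions that should leave the 4-pyranone intact.

Step 9
Reactants: 10 [(3R)-6-(benzyloxy)-8-hydroxy-3,7-dimethyl-1-oxoisochroman-5-yl]methyl(trimethyl)ammonium iodide, 14 methyl 3-(2,6-dimethyl-4-oxo-4H-pyran-3-yl)-3-oxopropanoate
Product: 17 6-{[(3R)-6-(benzyloxy)-8-hydroxy-3,7-dimethyl-1-oxoisochroman-5-yl]methyl}-5,7-dihydroxy-2-methyl-4H-chromen-4-one, via para-quinone methide 15 (not isolated), via keto ester adduct 16 (not isolated)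
Conditions: 14 (1.2 equiv), LiHMDS (1.2 equiv), THF–DMPU, −78 °C; add 10, then LiHMDS (1.0 equiv), −78 → 0 °C; then LiHMDS (3.5 equiv), 0 → 25 °C; aq HCl
Reagents that add atoms: none
Why: Proposed new method: deprotonation of the 8-OH of 10 expels NMe3 to give para-quinone methide 15, whose exocyclic CH2 is attacked by the lithium enolate of 14 at its only doubly activated carbon (1,6-addition with rearomatisation), which forms the bond between the bridging CH2 and the future chromone C6 in adduct 16; excess LiHMDS then deprotonates the pyranone 2-methyl group, this vinylogous carbanion attacks the methyl ester (intramolecular Claisen/Dieckmann condensation), and loss of methoxide and double enolisation give the 5,7-dihydroxy benzene ring. The closest known reaction types are 1,6-additions of β-dicarbonyl enolates to para-quinone methides, the lateral metalation–acylation of 2-methyl-4-pyranones with esters, and the biomimetic Claisen cyclisation of 3,5,7-triketo esters to acylphloroglucinols. One ring is closed, the carbocycle C4a–C5–C6–C7–C8–C8a, through the C7–C8 bond in a 6-(enolexo)-exo-trig acyl substitution whose cis geometry is enforced by the pyranone C2=C3 double bond. No lasting stereocentre is created, since the α-carbon of 16 becomes aromatic C6 and C3 of the lactone is remote from every acidic site. The step needs C- over O-alkylation and mono- over dialkylation of the keto ester (soft benzylic electrophile, hindered product, slight excess of 14) and ring closure from the 2-methyl and not the 6-methyl anion (only the former can reach the ester, and the anions equilibrate). Because the non-nucleophilic amide base never opens the pyranone, the bridge carbon is fixed at C6, between C5–OH and C7–OH, and cannot end up at C8.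

Step 10
Reactants: 17 6-{[(3R)-6-(benzyloxy)-8-hydroxy-3,7-dimethyl-1-oxoisochroman-5-yl]methyl}-5,7-dihydroxy-2-methyl-4H-chromen-4-one
Product: 18 6-{[(3R)-6-(benzyloxy)-8-hydroxy-3,7-dimethyl-1-oxoisochroman-5-yl]methyl}-5-hydroxy-7-methoxy-2-methyl-4H-chromen-4-one
Conditions: MeI (1.1 equiv), K2CO3 (1.2 equiv), acetone, rt
Reagents that add atoms: iodomethane CI
Why: Williamson methylation with one equivalent of MeI should occur only at the 7-OH, since the 5-OH and the 8'-OH are hydrogen-bonded to carbonyl groups and the 6'-oxygen is benzylated (the classical 7-O-selectivity of 5,7-dihydroxychromones).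

Step 11
Reactants: 18 6-{[(3R)-6-(benzyloxy)-8-hydroxy-3,7-dimethyl-1-oxoisochroman-5-yl]methyl}-5-hydroxy-7-methoxy-2-methyl-4H-chromen-4-one
Product: 19 (3R)-6,8-dihydroxy-5-[(5-hydroxy-7-methoxy-2-methyl-4-oxo-4H-chromen-6-yl)methyl]-3,7-dimethylisochroman-1-one
Conditions: H2 (1 atm), 10% Pd/C, EtOAc–MeOH, rt
Reagents that add atoms: none
Why: Catalytic hydrogenolysis of the benzyl ether over Pd/C at 1 atm and room temperature should free the 6'-OH without touching the chromone C2=C3 bond, the lactone or the diarylmethane.

**Compound list**
1 | 2,4-dimethoxy-3-methylbenzoic acid | COc1ccc(C(=O)O)c(OC)c1C | starting material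
2 | 2,4-dimethoxy-3-methylbenzoyl chloride | COc1ccc(C(Cl)=O)c(OC)c1C | intermediate
3 | N,N-diethyl-2,4-dimethoxy-3-methylbenzamide | CCN(CC)C(=O)c1ccc(OC)c(C)c1OC | intermediate
4 | (R)-propylene oxide | C[C@@H]1CO1 | starting material
5 | N,N-diethyl-6-[(2R)-2-hydroxypropyl]-2,4-dimethoxy-3-methylbenzamide | CCN(CC)C(=O)c1c(C[C@@H](C)O)cc(OC)c(C)c1OC | intermediate
6 | (3R)-6,8-dimethoxy-3,7-dimethylisochroman-1-one | COc1cc2C[C@@H](C)OC(=O)c2c(OC)c1C | intermediate
7 | (3R)-6,8-dihydroxy-3,7-dimethylisochroman-1-one | Cc1c(O)cc2C[C@@H](C)OC(=O)c2c1O | intermediate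
8 | (3R)-6-(benzyloxy)-8-hydroxy-3,7-dimethylisochroman-1-one | Cc1c(OCc2ccccc2)cc3C[C@@H](C)OC(=O)c3c1O | intermediate
9 | (3R)-6-(benzyloxy)-5-[(dimethylamino)methyl]-8-hydroxy-3,7-dimethylisochroman-1-one | Cc1c(OCc2ccccc2)c(CN(C)C)c3C[C@@H](C)OC(=O)c3c1O | intermediate
10 | [(3R)-6-(benzyloxy)-8-hydroxy-3,7-dimethyl-1-oxoisochroman-5-yl]methyl(trimethyl)ammonium iodide | Cc1c(OCc2ccccc2)c(C[N+](C)(C)C)c3C[C@@H](C)OC(=O)c3c1O.[I-] | intermediate
11 | dehydroacetic acid (3-acetyl-4-hydroxy-6-methyl-2H-pyran-2-one) | CC(=O)c1c(O)cc(C)oc1=O | starting material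
12 | 2,6-dimethyl-4-oxo-4H-pyran-3-carboxylic acid | Cc1cc(=O)c(C(=O)O)c(C)o1 | intermediate
13 | 3-(1H-imidazole-1-carbonyl)-2,6-dimethyl-4H-pyran-4-one | Cc1cc(=O)c(C(=O)n2ccnc2)c(C)o1 | intermediate
14 | methyl 3-(2,6-dimethyl-4-oxo-4H-pyran-3-yl)-3-oxopropanoate | COC(=O)CC(=O)c1c(C)oc(C)cc1=O | intermediate
15 | (3R)-6-(benzyloxy)-3,7-dimethyl-5-methylidene-3,4-dihydro-1H-isochromene-1,8(5H)-dione | C=C1C(OCc2ccccc2)=C(C)C(=O)C3=C1C[C@@H](C)OC3=O | intermediate
16 | methyl 2-{[(3R)-6-(benzyloxy)-8-hydroxy-3,7-dimethyl-1-oxoisochroman-5-yl]methyl}-3-(2,6-dimethyl-4-oxo-4H-pyran-3-yl)-3-oxopropanoate (both epimers at C2) | COC(=O)C(Cc1c(OCc2ccccc2)c(C)c(O)c3c1C[C@@H](C)OC3=O)C(=O)c1c(C)oc(C)cc1=O | intermediate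
17 | 6-{[(3R)-6-(benzyloxy)-8-hydroxy-3,7-dimethyl-1-oxoisochroman-5-yl]methyl}-5,7-dihydroxy-2-methyl-4H-chromen-4-one | Cc1cc(=O)c2c(O)c(Cc3c(OCc4ccccc4)c(C)c(O)c5c3C[C@@H](C)OC5=O)c(O)cc2o1 | intermediate
18 | 6-{[(3R)-6-(benzyloxy)-8-hydroxy-3,7-dimethyl-1-oxoisochroman-5-yl]methyl}-5-hydroxy-7-methoxy-2-methyl-4H-chromen-4-one | COc1cc2oc(C)cc(=O)c2c(O)c1Cc3c(OCc4ccccc4)c(C)c(O)c5c3C[C@@H](C)OC5=O | intermediate
19 | (3R)-6,8-dihydroxy-5-[(5-hydroxy-7-methoxy-2-methyl-4-oxo-4H-chromen-6-yl)methyl]-3,7-dimethylisochroman-1-one | COc1cc2oc(C)cc(=O)c2c(O)c1Cc1c(O)c(C)c(O)c2c1C[C@@H](C)OC2=O | target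

**Step count and risks**
Total step count: 11. Longest linear sequence: 9 steps (steps 1–6, then 9–11); the pyranone branch (steps 7–8) joins at step 9.

Steps most likely to fail:

1. Step 9 (Proposed new method). The ring closure may stall at adduct 16 because the lateral carbanion has to attack an ester that is deactivated by the neighbouring enolate. Alternatively, nucleophilic opening of the pyranone ring may scramble the connectivity. The fallback uses a preformed chromone as the carbon nucleophile and sets out from compound 10. Treating 10 with commercial noreugenin (5,7-dihydroxy-2-methyl-4H-chromen-4-one) and K2CO3 in aqueous acetonitrile at room temperature should generate quinone methide 15. The chromone bisphenolate should then be C-alkylated at C6, the carbon between the two phenolate oxygens and the usual site of nuclear alkylation of 5,7-dihydroxychromones in base; alkylation at C8 is the competing event and would have to be separated. The fallback comes back to the route at compound 17 and makes no compound outside the compound list (F0).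

2. Step 5. The hindered C5 position, flanked by the benzyloxy group and the ring CH2 and deactivated by the lactone carbonyl, may be too unreactive toward the iminium ion. The Mannich base may also lose amine under the basic conditions and self-condense through the quinone methide. The fallback sets out from compound 8 and installs the aminomethyl group by cross-coupling. Bromination with NBS in MeCN at 0 °C, para to the 8-OH, should give (3R)-6-(benzyloxy)-5-bromo-8-hydroxy-3,7-dimethylisochroman-1-one F1. Suzuki–Miyaura aminomethylation with potassium (dimethylaminomethyl)trifluoroborate (Pd(OAc)2, XPhos, Cs2CO3, THF–H2O, 80 °C) should then give the amine, and the fallback comes back to the route at compound 9.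

3. Step 7. Hydrolytic deacetylation (to 4-hydroxy-6-methyl-2-pyranone) or decarboxylation of the product may outrun the recyclisation. The fallback sets out from compound 11 and makes decarboxylation the intended path. Refluxing concentrated HCl should convert 11 into 2,6-dimethyl-4H-pyran-4-one F2 (also commercial). Electrophilic bromination with NBS in MeCN should give 3-bromo-2,6-dimethyl-4H-pyran-4-one F3. Palladium-catalysed hydroxycarbonylation (Pd(OAc)2, Xantphos, CO 1 atm, H2O, K2CO3, dioxane, 80 °C) should then reinstall the carboxyl group, and the fallback comes back to the route at compound 12.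

Further compounds
F0 | step 9 | none | none
F1 | step 5 | (3R)-6-(benzyloxy)-5-bromo-8-hydroxy-3,7-dimethylisochroman-1-one | Cc1c(OCc2ccccc2)c(Br)c3C[C@@H](C)OC(=O)c3c1O
F2 | step 7 | 2,6-dimethyl-4H-pyran-4-one | Cc1cc(=O)cc(C)o1
F3 | step 7 | 3-bromo-2,6-dimethyl-4H-pyran-4-one | Cc1cc(=O)c(Br)c(C)o1
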